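**Plan**
1. Retrosynthesis (chain numbered from the ketone carbon C1 to C18): the two aryl O–Si bonds are cut first, then C9–C10, then C6=C7, then aryl–C1; in the C10–C18 half, C12=C13 is cut.
2. Enabling feature: C9 is a secondary carbinol allylic to the E C10=C11 bond of the C10–C13 E,Z-diene. That is the retron of a terminal 1,3-enyne (C10≡C11) hydrometalated syn and added to a C9 aldehyde. The only ring, the benzene ring, holds the C1 ketone between two ortho silyloxy groups, which keeps C1=O out of the organozinc chemistry.
3. Forward: directed lithiation of the bis-MOM arene and opening of ε-caprolactone give the aryl ketone; a Z-Wittig reaction builds C6=C7; MOM is exchanged for TBS; oxidation gives the C9 aldehyde. The enyne comes from (Z)-hex-3-en-1-ol by a Z-Wittig reaction with a silyl ynal. A one-pot hydroboration/B-to-Zn exchange/catalytic asymmetric alkenylation joins the halves, and fluoride frees the phenols. No ring is formed.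
4. Stereochemistry: C9 (R) from ligand-controlled Si-face alkenyl transfer; 10E from syn hydroboration; 6Z and 12Z from salt-free Wittig reactions; 15Z from the starting hexenol.

Key step: step 14

Remark: (−)-MIB is assumed to deliver the alkenyl group to the Si face of the aldehyde, as it does in dialkylzinc additions; its antipode would be used if the sense proved opposite.

Step 1
Reactants: 1 5-methoxyresorcinol (5-methoxybenzene-1,3-diol)
Product: 2 bis-MOM ether 1-methoxy-3,5-bis(methoxymethoxy)benzene
Conditions: MOMCl, iPr2NEt, CH2Cl2, 0 °C to rt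
Reagents that add atoms: chloromethyl methyl ether (MOMCl), COCCl
Why: O-alkylation of both phenols (Williamson-type acetal ether formation) should install two MOM groups that later direct the metalation.

Step 2
Reactants: 2 bis-MOM ether; 3 ε-caprolactone (oxepan-2-one)
Product: 5 hydroxy ketone 6-hydroxy-1-[4-methoxy-2,6-bis(methoxymethoxy)phenyl]hexan-1-one, via aryllithium 4 (not isolated)
Conditions: n-BuLi, THF, 0 °C; then 3, −78 °C to 0 °C; then H2O
Reagents that add atoms: none
Why: Directed ortho-metalation should occur at the ring carbon flanked by the two chelating OMOM groups (stronger directors than OMe), and acyl substitution on the lactone should stop at the ketone because the 2,6-disubstituted aryl ketone resists a second addition.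

Step 3
Reactants: 5 hydroxy ketone
Product: 6 keto aldehyde 6-[4-methoxy-2,6-bis(methoxymethoxy)phenyl]-6-oxohexanal
Conditions: Dess–Martin periodinane, NaHCO3, CH2Cl2, 0 °C to rt
Reagents that add atoms: none
Why: Dess–Martin oxidation of the primary alcohol under buffered, base-free conditions should leave the MOM ethers and the ketone untouched and avoid aldol reactions of the keto aldehyde.

Step 4
Reactants: 7 (3-bromopropoxy)(tert-butyl)dimethylsilane
Product: 8 phosphonium salt [3-(tert-butyldimethylsilyloxy)propyl]triphenylphosphonium bromide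
Conditions: PPh3, MeCN, reflux
Reagents that add atoms: triphenylphosphine, c1ccc(cc1)P(c1ccccc1)c1ccccc1
Why: SN2 quaternization of triphenylphosphine by the primary bromide should give the Wittig salt with the silyl ether intact.

Step 5
Reactants: 8 phosphonium salt; 6 keto aldehyde
Product: 10 Z-alkene (Z)-9-(tert-butyldimethylsilyloxy)-1-[4-methoxy-2,6-bis(methoxymethoxy)phenyl]non-6-en-1-one, via ylide 9 (not isolated)
Conditions: NaHMDS, THF, 0 °C; then 6, −78 °C to rt
Reagents that add atoms: none
Why: Wittig olefination with a non-stabilized ylide under lithium-free conditions is kinetically Z-selective, and at −78 °C the aldehyde should react far faster than the hindered di-ortho-substituted aryl ketone.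

Step 6
Reactants: 10 Z-alkene
Product: 11 triol (Z)-1-(2,6-dihydroxy-4-methoxyphenyl)-9-hydroxynon-6-en-1-one
Conditions: conc. HCl (cat.), MeOH, 40 °C
Reagents that add atoms: none
Why: Acid-catalysed acetal exchange should cleave both aryl MOM ethers and methanolysis the alkyl silyl ether, while the isolated Z-alkene and the ketone are inert to dilute acid; acid is thereby used before the acid-sensitive dienyl carbinol exists.

Step 7
Reactants: 11 triol
Product: 12 tris-silyl ether (Z)-1-[2,6-bis(tert-butyldimethylsilyloxy)-4-methoxyphenyl]-9-(tert-butyldimethylsilyloxy)non-6-en-1-one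
Conditions: TBSCl, imidazole, DMAP (cat.), DMF, rt to 40 °C
Reagents that add atoms: tert-butyldimethylsilyl chloride (TBSCl), CC(C)(C)[Si](C)(C)Cl
Why: Imidazole-promoted silylation of all three hydroxyl groups should put fluoride-labile groups on the phenols, so that the final deprotection needs no acid.

Step 8
Reactants: 12 tris-silyl ether
Product: 13 alcohol (Z)-1-[2,6-bis(tert-butyldimethylsilyloxy)-4-methoxyphenyl]-9-hydroxynon-6-en-1-one
Conditions: CSA (cat.), MeOH/CH2Cl2, 0 °C
Reagents that add atoms: none
Why: Acid-catalysed methanolysis cleaves a primary alkyl TBS ether much faster than aryl TBS ethers, so only the C9 hydroxyl should be released (selective desilylation).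

Step 9
Reactants: 13 alcohol
Product: 14 aldehyde (Z)-9-[2,6-bis(tert-butyldimethylsilyloxy)-4-methoxyphenyl]-9-oxonon-3-enal
Conditions: Dess–Martin periodinane, NaHCO3, CH2Cl2, 0 °C; used at once without chromatography
Reagents that add atoms: none
Why: Dess–Martin oxidation with a solid bicarbonate buffer should give the Z-β,γ-unsaturated aldehyde without base or acid that would move C6=C7 into conjugation.

Step 10
Reactants: 15 (Z)-hex-3-en-1-ol
Product: 16 iodide (Z)-1-iodohex-3-ene
Conditions: I2, PPh3, imidazole, CH2Cl2, 0 °C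
Reagents that add atoms: iodine, II
Why: Appel iodination proceeds by SN2 displacement at the primary carbon and should leave the Z-alkene untouched.

Step 11
Reactants: 16 iodide
Product: 17 phosphonium salt [(Z)-hex-3-en-1-yl]triphenylphosphonium iodide
Conditions: PPh3, MeCN, reflux
Reagents that add atoms: triphenylphosphine, c1ccc(cc1)P(c1ccccc1)c1ccccc1
Why: SN2 quaternization of triphenylphosphine by the primary iodide should give the salt with the Z-alkene intact.

Step 12
Reactants: 17 phosphonium salt; 18 3-(trimethylsilyl)prop-2-ynal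
Product: 20 silyl enyne trimethyl[(3Z,6Z)-nona-3,6-dien-1-yn-1-yl]silane, via ylide 19 (not isolated)
Conditions: NaHMDS, THF, −78 °C; then 18, −78 °C to 0 °C
Reagents that add atoms: none
Why: Z-selective Wittig olefination of a non-stabilized ylide with the ynal should set 12Z, since 1,2-addition to the aldehyde outruns conjugate addition at −78 °C and the silyl group protects the alkyne terminus.

Step 13
Reactants: 20 silyl enyne
Product: 21 enyne (3Z,6Z)-nona-3,6-dien-1-yne
Conditions: K2CO3 (cat.), MeOH, rt; kept as a pentane solution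
Reagents that add atoms: none
Why: Base-catalysed methanolysis of the C(sp)–Si bond (protodesilylation) should free the terminal alkyne without touching the Z-alkenes.

Step 14
Reactants: 21 enyne; 14 aldehyde
Product: 24 dienol (6Z,9R,10E,12Z,15Z)-1-[2,6-bis(tert-butyldimethylsilyloxy)-4-methoxyphenyl]-9-hydroxyoctadeca-6,10,12,15-tetraen-1-one, via dienylborane 22 (not isolated), via dienylzinc 23 (not isolated)
Conditions: Cy2BH (from BH3·SMe2 and cyclohexene), toluene, 0 °C to rt; Me2Zn, −78 °C; (−)-MIB (5 mol%), then 14 added slowly, −10 °C; then H2O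
Reagents that add atoms: none
Why: Dicyclohexylborane should add syn and anti-Markovnikov to the terminal alkyne C10≡C11 faster than to the two Z-disubstituted alkenes; boron-to-zinc exchange with Me2Zn then gives the dienyl(methyl)zinc with retention of geometry, and the zinc aminoalkoxide of (−)-MIB binds aldehyde and alkenylzinc in a bimetallic six-membered transition state that transfers the alkenyl group to C9. The closest known reaction type is the one-pot alkyne hydroboration/transmetalation/amino-alcohol-catalysed enantioselective alkenylzinc addition to aldehydes, which includes dienylzinc reagents made from enynes. No ring is closed. The new stereocentre C9 is controlled by the chiral ligand (Si-face transfer gives R), and the E geometry of C10=C11 follows from the syn hydroboration, while 12Z and 15Z are carried through unchanged. The step needs the aldehyde to react in preference to the aryl ketone, which the two ortho silyloxy groups (twisting and shielding C1=O) and the low reactivity of organozincs toward ketones should secure; alkenyl transfer in preference to methyl transfer, which the faster transfer of sp2 groups from zinc secures; and survival of the skipped enal, which the weakly basic zinc reagents, −10 °C and slow aldehyde addition favour.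

Step 15
Reactants: 24 dienol
Product: 25 target (6Z,9R,10E,12Z,15Z)-1-(2,6-dihydroxy-4-methoxyphenyl)-9-hydroxyoctadeca-6,10,12,15-tetraen-1-one
Conditions: TBAF, AcOH, THF, 0 °C
Reagents that add atoms: none
Why: Fluoride-mediated desilylation of the two aryl silyl ethers under acetic acid buffering should free the phenols without acid strong enough to ionize the dienyl carbinol and without strongly basic phenoxide conditions.

**Compound list**
1 | 5-methoxyresorcinol (5-methoxybenzene-1,3-diol) | COc1cc(O)cc(O)c1 | starting material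
2 | 1-methoxy-3,5-bis(methoxymethoxy)benzene | COCOc1cc(OC)cc(OCOC)c1 | intermediate
3 | ε-caprolactone (oxepan-2-one) | O=C1CCCCCO1 | starting material
4 | [4-methoxy-2,6-bis(methoxymethoxy)phenyl]lithium | [Li]c1c(OCOC)cc(OC)cc1OCOC | intermediate (not isolated)
5 | 6-hydroxy-1-[4-methoxy-2,6-bis(methoxymethoxy)phenyl]hexan-1-one | OCCCCCC(=O)c1c(OCOC)cc(OC)cc1OCOC | intermediate
6 | 6-[4-methoxy-2,6-bis(methoxymethoxy)phenyl]-6-oxohexanal | O=CCCCCC(=O)c1c(OCOC)cc(OC)cc1OCOC | intermediate
7 | (3-bromopropoxy)(tert-butyl)dimethylsilane | BrCCCO[Si](C)(C)C(C)(C)C | starting material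
8 | [3-(tert-butyldimethylsilyloxy)propyl]triphenylphosphonium bromide | CC(C)(C)[Si](C)(C)OCCC[P+](c1ccccc1)(c1ccccc1)c1ccccc1.[Br-] | intermediate
9 | [3-(tert-butyldimethylsilyloxy)propylidene]triphenylphosphorane | CC(C)(C)[Si](C)(C)OCCC=P(c1ccccc1)(c1ccccc1)c1ccccc1 | intermediate (not isolated)
10 | (Z)-9-(tert-butyldimethylsilyloxy)-1-[4-methoxy-2,6-bis(methoxymethoxy)phenyl]non-6-en-1-one | CC(C)(C)[Si](C)(C)OCC/C=C\CCCCC(=O)c1c(OCOC)cc(OC)cc1OCOC | intermediate
11 | (Z)-1-(2,6-dihydroxy-4-methoxyphenyl)-9-hydroxynon-6-en-1-one | OCC/C=C\CCCCC(=O)c1c(O)cc(OC)cc1O | intermediate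
12 | (Z)-1-[2,6-bis(tert-butyldimethylsilyloxy)-4-methoxyphenyl]-9-(tert-butyldimethylsilyloxy)non-6-en-1-one | CC(C)(C)[Si](C)(C)OCC/C=C\CCCCC(=O)c1c(O[Si](C)(C)C(C)(C)C)cc(OC)cc1O[Si](C)(C)C(C)(C)C | intermediate
13 | (Z)-1-[2,6-bis(tert-butyldimethylsilyloxy)-4-methoxyphenyl]-9-hydroxynon-6-en-1-one | OCC/C=C\CCCCC(=O)c1c(O[Si](C)(C)C(C)(C)C)cc(OC)cc1O[Si](C)(C)C(C)(C)C | intermediate
14 | (Z)-9-[2,6-bis(tert-butyldimethylsilyloxy)-4-methoxyphenyl]-9-oxonon-3-enal | O=CC/C=C\CCCCC(=O)c1c(O[Si](C)(C)C(C)(C)C)cc(OC)cc1O[Si](C)(C)C(C)(C)C | intermediate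
15 | (Z)-hex-3-en-1-ol | CC/C=C\CCO | starting material
16 | (Z)-1-iodohex-3-ene | CC/C=C\CCI | intermediate
17 | [(Z)-hex-3-en-1-yl]triphenylphosphonium iodide | CC/C=C\CC[P+](c1ccccc1)(c1ccccc1)c1ccccc1.[I-] | intermediate
18 | 3-(trimethylsilyl)prop-2-ynal | C[Si](C)(C)C#CC=O | starting material
19 | [(Z)-hex-3-en-1-ylidene]triphenylphosphorane | CC/C=C\CC=P(c1ccccc1)(c1ccccc1)c1ccccc1 | intermediate (not isolated)
20 | trimethyl[(3Z,6Z)-nona-3,6-dien-1-yn-1-yl]silane | CC/C=C\C/C=C\C#C[Si](C)(C)C | intermediate
21 | (3Z,6Z)-nona-3,6-dien-1-yne | CC/C=C\C/C=C\C#C | intermediate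
22 | dicyclohexyl[(1E,3Z,6Z)-nona-1,3,6-trien-1-yl]borane | CC/C=C\C/C=C\C=C\B(C1CCCCC1)C1CCCCC1 | intermediate (not isolated)
23 | methyl[(1E,3Z,6Z)-nona-1,3,6-trien-1-yl]zinc | CC/C=C\C/C=C\C=C\[Zn]C | intermediate (not isolated)
24 | (6Z,9R,10E,12Z,15Z)-1-[2,6-bis(tert-butyldimethylsilyloxy)-4-methoxyphenyl]-9-hydroxyoctadeca-6,10,12,15-tetraen-1-one | CC/C=C\C/C=C\C=C\[C@H](O)C/C=C\CCCCC(=O)c1c(O[Si](C)(C)C(C)(C)C)cc(OC)cc1O[Si](C)(C)C(C)(C)C | intermediate
25 | (6Z,9R,10E,12Z,15Z)-1-(2,6-dihydroxy-4-methoxyphenyl)-9-hydroxyoctadeca-6,10,12,15-tetraen-1-one | CC/C=C\C/C=C\C=C\[C@H](O)C/C=C\CCCCC(=O)c1c(O)cc(OC)cc1O | target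

**Step count**
Total steps: 15. Longest linear sequence: 10 steps (steps 1, 2, 3, 5, 6, 7, 8, 9, 14, 15).

**Steps most likely to fail**

Step 14. The alkenyl transfer to the α-unbranched aldehyde may discriminate the two faces incompletely, and methyl transfer or enolization of the aldehyde by the zinc species may compete. The fallback sets out from 21 and comes back at 24. Hydrozirconation of 21 with Cp2Zr(H)Cl in THF would give chlorobis(cyclopentadienyl)[(1E,3Z,6Z)-nona-1,3,6-trien-1-yl]zirconium F1 (not isolated), and iodinolysis with I2 at 0 °C would give (1E,3Z,6Z)-1-iodonona-1,3,6-triene F2. An asymmetric Nozaki–Hiyama–Kishi coupling of F2 with 14 (CrCl2, NiCl2 cat., chiral oxazoline sulfonamide ligand, Et3N, THF) would then give 24. The organochromium reagent is non-basic and aldehyde-selective, and the ligand enantiomer is chosen for Si-face addition.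

Step 9. The C6=C7 double bond may migrate into conjugation with the aldehyde, with loss of the Z geometry, during oxidation, work-up or the coupling. The fallback sets out from 13 and comes back at 24 without a free aldehyde. Oxidation of 13 with TEMPO (cat.) and PhI(OAc)2 in MeCN/H2O would give (Z)-9-[2,6-bis(tert-butyldimethylsilyloxy)-4-methoxyphenyl]-9-oxonon-3-enoic acid F3. Treatment with 1-chloro-N,N,2-trimethylprop-1-en-1-amine under neutral conditions would give (Z)-9-[2,6-bis(tert-butyldimethylsilyloxy)-4-methoxyphenyl]-9-oxonon-3-enoyl chloride F4. Negishi acylation of F4 with dienylzinc 23 (made as in step 14) under Pd(PPh3)4 catalysis would give (6Z,10E,12Z,15Z)-1-[2,6-bis(tert-butyldimethylsilyloxy)-4-methoxyphenyl]octadeca-6,10,12,15-tetraene-1,9-dione F5. Corey–Bakshi–Shibata reduction of F5 [(S)-Me-CBS cat., catecholborane, toluene, −78 °C] would give 24; the dienyl group acts as the large substituent, and the hindered aryl ketone should be left alone.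

Step 12. The Wittig reaction with the ynal may leak to the E-enyne, and the ylide may add in conjugate fashion to the ynal. The fallback sets out from 15 and comes back at 20. Dess–Martin oxidation of 15 would give (Z)-hex-3-enal F6. Stork–Zhao olefination [(iodomethyl)triphenylphosphonium iodide, NaHMDS, THF, −78 °C] would give (1Z,4Z)-1-iodohepta-1,4-diene F7. Sonogashira coupling of F7 with ethynyltrimethylsilane (Pd(PPh3)4, CuI, Et2NH) would give 20 with retention of the alkene geometry.

**Further compounds**
F1 | step 14 | chlorobis(cyclopentadienyl)[(1E,3Z,6Z)-nona-1,3,6-trien-1-yl]zirconium | CC/C=C\C/C=C\C=C\[Zr](Cl)(C1C=CC=C1)C1C=CC=C1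
F2 | step 14 | (1E,3Z,6Z)-1-iodonona-1,3,6-triene | CC/C=C\C/C=C\C=C\I
F3 | step 9 | (Z)-9-[2,6-bis(tert-butyldimethylsilyloxy)-4-methoxyphenyl]-9-oxonon-3-enoic acid | OC(=O)C/C=C\CCCCC(=O)c1c(O[Si](C)(C)C(C)(C)C)cc(OC)cc1O[Si](C)(C)C(C)(C)C
F4 | step 9 | (Z)-9-[2,6-bis(tert-butyldimethylsilyloxy)-4-methoxyphenyl]-9-oxonon-3-enoyl chloride | ClC(=O)C/C=C\CCCCC(=O)c1c(O[Si](C)(C)C(C)(C)C)cc(OC)cc1O[Si](C)(C)C(C)(C)C
F5 | step 9 | (6Z,10E,12Z,15Z)-1-[2,6-bis(tert-butyldimethylsilyloxy)-4-methoxyphenyl]octadeca-6,10,12,15-tetraene-1,9-dione | CC/C=C\C/C=C\C=C\C(=O)C/C=C\CCCCC(=O)c1c(O[Si](C)(C)C(C)(C)C)cc(OC)cc1O[Si](C)(C)C(C)(C)C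
F6 | step 12 | (Z)-hex-3-enal | CC/C=C\CC=O
F7 | step 12 | (1Z,4Z)-1-iodohepta-1,4-diene | CC/C=C\C/C=C\I
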